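Count the warm hours.

| flask | starting complex | incoming ligand | leaving ligand | temperature | remark | time |
|---|---|---|---|---|---|---|
| blue | 10 mM | 10.5 mM | 5 mM | 15 °C | run made earlier |  |
| green | 10 mM | 10.5 mM | 2.5 mM | 26 °C | run made earlier |  |
| red | 10 mM | 10.5 mM | 3.8 mM | 15 °C | run made earlier |  |
| alder | 10 mM (fed, over 6.0 h) | 10.5 mM | 5.00 mM |  | the addition at −10 °C, then warmed to 20 °C; the feed brings no volume worth counting | 15 h |
| oak | 10 mM (fed, over 6.0 h) | 10.5 mM | 5.00 mM | 20 °C | all else is in the flask from the start; the feed brings no volume worth counting | 15 h |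
| larch | 10 mM | 10.5 mM (fed, over 6.0 h) | 5.00 mM | 20 °C | all else is in the flask from the start; the feed brings no volume worth counting | 15 h |
| ash | 10 mM (in portions, 4, over 6.0 h) | 10.5 mM | 5.00 mM | 20 °C | first portion at the start, last at 6.0 h | 15 h |

- blue (time / h: complex with two exchanged / %, side product / %): 1.33: 0, 0.2; 2.00: 0.2, 0.2; 3.00: 1.1, 0.6; 4.00: 1.0, 0.9; 6.00: 1.4, 0.7; 10.0: 2.7, 2.1; 15.0: 4.4, 3.1
- green (time / h: complex with two exchanged / %, side product / %): 0.667: 1.0, 0; 1.00: 0.1, 0.2; 1.50: 1.1, 1.0; 2.50: 2.1, 2.5; 4.00: 3.1, 2.8; 6.00: 3.3, 6.4; 10.0: 2.7, 8.4
- red (time / h: complex with two exchanged / %, side product / %): 1.33: 0.3, 0; 2.50: 0.3, 0; 4.00: 0, 0.5; 5.00: 1.3, 0.6; 6.00: 2.5, 0.4; 8.00: 3.0, 0.5; 10.0: 3.3, 2.1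

(each reading ± 0.5 percentage points)

- steps under discussion: complex with one exchanged + incoming ligand <-> leaving ligand + complex with two exchanged; complex with one exchanged -> side product; starting complex + incoming ligand <-> leaving ligand + complex with one exchanged

- the flask that comes out highest in share of complex with two exchanged in complex with two exchanged plus side product, or "all alike" when all lie within 1.5 percentage points (alder / oak / larch / ash / all alike)
- share of complex with two exchanged in complex with two exchanged plus side product at the end, alder
- share of complex with two exchanged in complex with two exchanged plus side product at the end, oak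
- share of complex with two exchanged in complex with two exchanged plus side product at the end, larch
- share of complex with two exchanged in complex with two exchanged plus side product at the end, ash

1. I start with the green run. From 4.00 h to 10.0 h, c(complex with two exchanged) stays between 2.7% and 3.3%, while c(side product) climbs from 2.8% to 8.4%. So I treat the first as capped and let the second grow with time.

2. Taking the last reading of each run, with its scatter, side product per hour in green at 26 °C reads 4.06 times that in blue at 15 °C, though green also has less leaving ligand. The drop from 20 °C to alder's −10 °C is wider than the step from 15 °C to 26 °C, so I count alder's cold hours as lost.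

3. Warm hours are the mean time the charged starting complex spends at 20 °C. Oak, fed evenly, gets 12.0 h. Ash, with evenly spaced portions, gets 12.0 h. Alder gets 9.00 h. For alder that gives 0.750, the warm-hour ratio, a flask's warm hours divided by oak's.

4. Now I turn the question round. For "all alike", alder's gap over oak must stay below 1.5 percentage points. The share here is the selectivity. If the complex with two exchanged is capped and side product follows warm hours, the odds of that share scale as one over the ratio. Near an even share, the gap is then about a quarter of ln(1/ratio). So the ratio would have to stand higher than 0.942, but alder stands at 0.750. My gap is 7.2 points, and ash should sit with oak.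

5. The forecast says alder, with alder 52%, oak 48%, larch 44% and ash 48%: “Feeding the complex only shortens the effective time, by about 3 h, so oak and ash are nearly alike”. Its gap between alder and oak is 4 points, smaller than mine.

The flask that comes out highest is alder: alder 46.7%, oak 41.3%, larch 40.6%, ash 41.1%, so alder's lead over oak is 5.4 points.

    complex with one exchanged + incoming ligand ⇌ leaving ligand + complex with two exchanged (K = 0.260, k = 5.90 M⁻¹ h⁻¹, Ea = 59.0 kJ mol⁻¹, ΔH = −35.0 kJ mol⁻¹)
    complex with one exchanged → side product (k = 0.0310 h⁻¹, Ea = 101 kJ mol⁻¹)
    starting complex + incoming ligand ⇌ leaving ligand + complex with one exchanged (K = 0.160, k = 12.0 M⁻¹ h⁻¹, Ea = 54.0 kJ mol⁻¹, ΔH = −31.0 kJ mol⁻¹)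
    (constants at 20 °C)

At 15.0 h, alder holds 3.62% side product and oak 4.82%, a ratio of 0.751 beside my 0.750. Ash, with a warm-hour ratio of 1.00, ends with 4.85% side product, and 0.750 times that gives 3.64%, beside the 3.62% in alder.

The runs are simulated from invented constants, and the scatter is random.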